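**Plan**

1. Isoflavone numbering is used (O1, C2, C3, C4, C4a, C5–C8, C8a; primed positions in ring B). Retrosynthetically the phenols at C5 and C7 are masked as MOM ethers, the C2=C3 double bond is taken back to the isoflavanone, and ring C is cut at three bonds: C4a–C4, C4–C3 and O1–C2.
2. The enabling feature is that C4 is a ketone carbon held between C4a of ring A and C3, the carbon that bears ring B. It can therefore enter as carbon monoxide between an aryl iodide at C4a and a 1-arylvinylboron unit that supplies C3, C2 and ring B, while the phenol oxygen ortho to the iodide becomes O1.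
3. Forward, ring A is made first as an iodophenol: borylation and oxidation of bis-MOM 2-methoxyresorcinol give a mirror-symmetric phenol, so iodination has one outcome and the methoxy group must end at C6. Ring B is made separately as a vinylboronate from 4'-hydroxyacetophenone and prenyl bromide.
4. Ring C is the only ring formed. It closes in the three-component carbonylative coupling and oxa-Michael step, after which dehydrogenation and MOM removal give the target.
5. Stereochemistry: the target is achiral. The C3 centre of the isoflavanone forms racemic and becomes sp2 on dehydrogenation, and the prenyl alkene has no geometry.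

Key step: step 8

Remark: 2-methoxyresorcinol, 4'-hydroxyacetophenone, prenyl bromide and carbon monoxide are taken as commercial; "prenyl" means 3-methylbut-2-enyl throughout.

**Route**

Step 1
Reactants: 1 2-methoxyresorcinol
Product: 2 2-methoxy-1,3-bis(methoxymethoxy)benzene
Conditions: NaH, MOMCl, DMF, 0 °C → rt
Reagents that add atoms: chloromethyl methyl ether (MOMCl), COCCl
Why: Double Williamson-type O-alkylation of the sodium phenoxides with the reactive α-chloro ether gives the bis-MOM acetal, which is stable to the basic, organometallic and oxidative steps that follow.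

Step 2
Reactants: 2 2-methoxy-1,3-bis(methoxymethoxy)benzene
Product: 3 2-[4-methoxy-3,5-bis(methoxymethoxy)phenyl]-4,4,5,5-tetramethyl-1,3,2-dioxaborolane
Conditions: [Ir(OMe)(cod)]2 (cat.), dtbpy (cat.), B2pin2, THF, 80 °C
Reagents that add atoms: bis(pinacolato)diboron (B2pin2), CC1(C)OB(B2OC(C)(C)C(C)(C)O2)OC1(C)C
Why: Iridium-catalysed aromatic C–H borylation is governed by sterics, and C5 of 2 is the only ring C–H without an ortho substituent, so a single arylboronate is expected.

Step 3
Reactants: 3 2-[4-methoxy-3,5-bis(methoxymethoxy)phenyl]-4,4,5,5-tetramethyl-1,3,2-dioxaborolane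
Product: 4 4-methoxy-3,5-bis(methoxymethoxy)phenol
Conditions: H2O2 (30% aq), NaOH (aq), THF, 0 °C → rt
Reagents that add atoms: hydrogen peroxide, OO
Why: Oxidation of an arylboronic ester with alkaline hydrogen peroxide proceeds by 1,2-migration of the aryl group from boron to oxygen and leaves the MOM acetals untouched.

Step 4
Reactants: 4 4-methoxy-3,5-bis(methoxymethoxy)phenol
Product: 5 2-iodo-4-methoxy-3,5-bis(methoxymethoxy)phenol
Conditions: NIS (1.0 equiv), MeCN, −20 → 0 °C, dark
Reagents that add atoms: N-iodosuccinimide (NIS), O=C1CCC(=O)N1I
Why: Electrophilic aromatic iodination of the strongly activated phenol can only occur ortho to the hydroxyl (the para position carries the methoxy group), the two ortho positions are equivalent by mirror symmetry, and one equivalent of NIS at low temperature should stop at the mono-iodide.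

Step 5
Reactants: 6 4'-hydroxyacetophenone; 7 prenyl bromide (1-bromo-3-methylbut-2-ene)
Product: 8 4'-(prenyloxy)acetophenone
Conditions: K2CO3, acetone, reflux
Reagents that add atoms: none
Why: Williamson ether synthesis, in which the phenoxide displaces bromide from the primary allylic bromide at oxygen.

Step 6
Reactants: 8 4'-(prenyloxy)acetophenone
Product: 9 1-[4-(prenyloxy)phenyl]vinyl trifluoromethanesulfonate
Conditions: KN(SiMe3)2, THF, −78 °C; then PhNTf2, −78 → 0 °C
Reagents that add atoms: N-phenylbis(trifluoromethanesulfonimide) (PhNTf2), O=S(=O)(N(c1ccccc1)S(=O)(=O)C(F)(F)F)C(F)(F)F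
Why: Enol triflate formation: the methyl ketone has a single enolisable position, and its potassium enolate is sulfonylated on oxygen by PhNTf2 at low temperature, conditions that do not touch the prenyl ether.

Step 7
Reactants: 9 1-[4-(prenyloxy)phenyl]vinyl trifluoromethanesulfonate
Product: 10 2-{1-[4-(prenyloxy)phenyl]vinyl}-4,4,5,5-tetramethyl-1,3,2-dioxaborolane
Conditions: B2pin2, PdCl2(PPh3)2 (cat.), PPh3 (cat.), KOPh, toluene, 50 °C
Reagents that add atoms: bis(pinacolato)diboron (B2pin2), CC1(C)OB(B2OC(C)(C)C(C)(C)O2)OC1(C)C
Why: Miyaura borylation of an alkenyl triflate (oxidative addition, phenoxide-assisted transmetalation with B2pin2, reductive elimination), in which the weak base KOPh suppresses Suzuki homocoupling and the trisubstituted allylic ether ionises too slowly at palladium to interfere.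

Step 8
Reactants: 5 2-iodo-4-methoxy-3,5-bis(methoxymethoxy)phenol; 10 2-{1-[4-(prenyloxy)phenyl]vinyl}-4,4,5,5-tetramethyl-1,3,2-dioxaborolane; 11 carbon monoxide
Product: 13 racemic 6-methoxy-5,7-bis(methoxymethoxy)-3-[4-(prenyloxy)phenyl]chroman-4-one, via aryl vinyl ketone 12 (not isolated)
Conditions: Pd(OAc)2 (cat.), Xantphos (cat.), K2CO3, CO (3 bar), anisole with a little H2O, 80 °C
Reagents that add atoms: none
Why: Zerovalent palladium formed from Pd(OAc)2 and Xantphos inserts into the C–I bond of 5, migratory insertion of CO gives the aroylpalladium complex, and base-assisted transmetalation with boronate 10 followed by reductive elimination creates the C4a–C4 and C4–C3 bonds of ketone 12. The ortho phenoxide of 12 then adds to the terminal CH2 of the 2-aryl enone in a 6-endo-trig oxa-Michael closure that forms O1–C2 and so ring C. The closest known reaction types are the carbonylative Suzuki–Miyaura coupling of aryl iodides with alkenylboron reagents to aryl vinyl ketones and the base-induced ring closure of 2'-hydroxy α-methylene deoxybenzoins used in classical isoflavanone syntheses. C3 becomes a stereocentre when the resulting enolate is protonated without any controlling element, so 13 is racemic, which is of no consequence because C3 turns sp2 in step 9. The step needs CO insertion to come before transmetalation and the boronate to win over the phenoxide at the acyl complex: the electron-rich aryl–palladium bond flanked by two ortho oxygen substituents transmetalates slowly but inserts CO readily, the wide bite angle of Xantphos and the CO pressure hold the catalyst at the acyl stage, and the hindered acyl group is poorly accessible to an external phenoxide. The site of ring fusion is fixed by the position of iodine in 5, so the methoxy group can only end at C6.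

Step 9
Reactants: 13 racemic 6-methoxy-5,7-bis(methoxymethoxy)-3-[4-(prenyloxy)phenyl]chroman-4-one
Product: 14 6-methoxy-5,7-bis(methoxymethoxy)-3-[4-(prenyloxy)phenyl]-4H-chromen-4-one
Conditions: IBX, DMSO, 75 °C
Reagents that add atoms: none
Why: IBX dehydrogenation of a ketone to the enone: C3 is the only α-position, it is benzylic and readily enolised, and oxidation there gives the C2=C3 bond of the aromatic 4-pyranone while the MOM acetals, the aryl ethers and the trisubstituted alkene are inert to IBX.

Step 10
Reactants: 14 6-methoxy-5,7-bis(methoxymethoxy)-3-[4-(prenyloxy)phenyl]-4H-chromen-4-one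
Product: 15 5,7-dihydroxy-6-methoxy-3-[4-(prenyloxy)phenyl]-4H-chromen-4-one
Conditions: HCl (about 1 M), MeOH–THF, rt → 40 °C
Reagents that add atoms: none
Why: Acid-catalysed methanolysis of the MOM acetals through oxocarbenium ions is much faster than ionisation of the allylic aryl ether or addition to the trisubstituted alkene, so dilute acid at or slightly above room temperature should free both phenols (the chelated 5-O-MOM first) and leave the prenyl ether in place.

**Compound list**

1 | 2-methoxyresorcinol (2-methoxybenzene-1,3-diol) | COc1c(O)cccc1O | starting material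
2 | 2-methoxy-1,3-bis(methoxymethoxy)benzene | COCOc1cccc(OCOC)c1OC | intermediate
3 | 2-[4-methoxy-3,5-bis(methoxymethoxy)phenyl]-4,4,5,5-tetramethyl-1,3,2-dioxaborolane | COCOc1cc(B2OC(C)(C)C(C)(C)O2)cc(OCOC)c1OC | intermediate
4 | 4-methoxy-3,5-bis(methoxymethoxy)phenol | COCOc1cc(O)cc(OCOC)c1OC | intermediate
5 | 2-iodo-4-methoxy-3,5-bis(methoxymethoxy)phenol | COc1c(OCOC)cc(O)c(I)c1OCOC | intermediate
6 | 4'-hydroxyacetophenone | CC(=O)c1ccc(O)cc1 | starting material
7 | prenyl bromide (1-bromo-3-methylbut-2-ene) | CC(C)=CCBr | starting material
8 | 4'-(prenyloxy)acetophenone (1-[4-(3-methylbut-2-enyloxy)phenyl]ethanone) | CC(=O)c1ccc(OCC=C(C)C)cc1 | intermediate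
9 | 1-[4-(prenyloxy)phenyl]vinyl trifluoromethanesulfonate | C=C(OS(=O)(=O)C(F)(F)F)c1ccc(OCC=C(C)C)cc1 | intermediate
10 | 2-{1-[4-(prenyloxy)phenyl]vinyl}-4,4,5,5-tetramethyl-1,3,2-dioxaborolane | CC(C)=CCOc1ccc(C(=C)B2OC(C)(C)C(C)(C)O2)cc1 | intermediate
11 | carbon monoxide | [C-]#[O+] | starting material
12 | 1-[2-hydroxy-5-methoxy-4,6-bis(methoxymethoxy)phenyl]-2-[4-(prenyloxy)phenyl]prop-2-en-1-one (aryl vinyl ketone, not isolated) | COc1c(OCOC)cc(O)c(C(=O)C(=C)c2ccc(OCC=C(C)C)cc2)c1OCOC | intermediate
13 | racemic 6-methoxy-5,7-bis(methoxymethoxy)-3-[4-(prenyloxy)phenyl]chroman-4-one | COc1c(OCOC)cc2c(c1OCOC)C(=O)C(c1ccc(OCC=C(C)C)cc1)CO2 | intermediate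
14 | 6-methoxy-5,7-bis(methoxymethoxy)-3-[4-(prenyloxy)phenyl]-4H-chromen-4-one | COc1c(OCOC)cc2occ(-c3ccc(OCC=C(C)C)cc3)c(=O)c2c1OCOC | intermediate
15 | 5,7-dihydroxy-6-methoxy-3-[4-(prenyloxy)phenyl]-4H-chromen-4-one | COc1c(O)cc2occ(-c3ccc(OCC=C(C)C)cc3)c(=O)c2c1O | target

**Step count**

Total: 10 steps. Longest linear sequence: 7 steps (steps 1–4, then 8–10); the ring B branch (steps 5–7) joins at step 8.

**Steps most likely to fail**

1. Step 8. Transmetalation may occur before CO insertion and give the non-carbonylative vinylphenol. The phenoxide may instead capture the acylpalladium complex and give aryl esters, or the vinylboronate may be lost by protodeboronation. The fallback sets out from phenol 4 and vinyl triflate 9 and comes back to the route at isoflavanone 13; it also bypasses boronate 10. Magnesium-mediated ortho-formylation of 4 (MgCl2, Et3N, paraformaldehyde, MeCN, reflux) should give 2-hydroxy-5-methoxy-4,6-bis(methoxymethoxy)benzaldehyde F1. A Nozaki–Hiyama–Kishi coupling of F1 with 9 (CrCl2, catalytic NiCl2, DMF, rt) should then form the C4–C3 bond and give the racemic allylic alcohol 2-{1-hydroxy-2-[4-(prenyloxy)phenyl]prop-2-enyl}-4-methoxy-3,5-bis(methoxymethoxy)phenol F2. Oxidation of this benzylic, allylic carbinol with MnO2 in CH2Cl2 should give ketone 12, which closes to 13 on brief treatment with K2CO3.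

2. Step 10. The allylic aryl ether may ionise under the acid, with loss of the prenyl group and possible re-attachment of the prenyl cation to ring A, or methanol may add across the alkene, before the slower 7-O-MOM group is gone. The fallback sets out from isoflavone 14 and comes back at target 15. Methanolic HCl at reflux is used deliberately to remove both MOM groups and the prenyl ether, which should give tectorigenin F3 (5,7,4'-trihydroxy-6-methoxyisoflavone). Treatment of F3 with KOt-Bu (2 equiv) in DMF forms the 7,4'-dianion. Its 4'-phenoxide is the more nucleophilic site because the 7-phenoxide is delocalised into the pyranone carbonyl and the 5-hydroxyl stays chelated. One equivalent of prenyl bromide 7 should therefore alkylate O4' selectively, as is known for dianions of 5,7,4'-trihydroxyisoflavones.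

3. Step 9. Oxidation at the hindered tertiary C3 may be sluggish, and prolonged heating invites oxidation at the allylic ether methylene or loss of the 5-O-MOM group to the acidic iodine by-product. The fallback sets out from isoflavanone 13 and comes back at isoflavone 14. Enolisation with LiN(SiMe3)2 and trapping with Me3SiCl (THF, −78 °C) should give the silyl enol ether 6-methoxy-5,7-bis(methoxymethoxy)-3-[4-(prenyloxy)phenyl]-4-(trimethylsilyloxy)-2H-chromene F4. Saegusa–Ito oxidation (Pd(OAc)2, MeCN, rt) then gives 14 by β-hydride elimination of a C2 hydrogen from the C3-bound palladium enolate.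

**Further compounds**

F1 | step 8 | 2-hydroxy-5-methoxy-4,6-bis(methoxymethoxy)benzaldehyde | COc1c(OCOC)cc(O)c(C=O)c1OCOC
F2 | step 8 | racemic 2-{1-hydroxy-2-[4-(prenyloxy)phenyl]prop-2-enyl}-4-methoxy-3,5-bis(methoxymethoxy)phenol | COc1c(OCOC)cc(O)c(C(O)C(=C)c2ccc(OCC=C(C)C)cc2)c1OCOC
F3 | step 10 | tectorigenin (5,7,4'-trihydroxy-6-methoxyisoflavone) | COc1c(O)cc2occ(-c3ccc(O)cc3)c(=O)c2c1O
F4 | step 9 | 6-methoxy-5,7-bis(methoxymethoxy)-3-[4-(prenyloxy)phenyl]-4-(trimethylsilyloxy)-2H-chromene | COc1c(OCOC)cc2c(c1OCOC)C(O[Si](C)(C)C)=C(c1ccc(OCC=C(C)C)cc1)CO2
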